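## Retrosynthetic overview

1. Target 20 comes from Pinnick oxidation of aldehyde 19, which comes from an intramolecular Diels–Alder (IMDA) reaction of the acyclic (6S)-pentaenal 18. That single step closes both the cyclohexene and the cyclopentene (bonds C3–C7 and C2–C10) and sets four stereocentres under control of C6.
2. Pentaene 16 (precursor of 18) is made by the key C5–C6 bond formation: a Ni-catalysed enantioconvergent allyl–alkenyl coupling of racemic trienyl carbonate 15 with (Z)-dienylboronate 6, which sets C6.
3. Boronate 6 comes from a Negishi coupling of an alkenylzinc (propargyl alcohol carboalumination product) with (Z)-2-bromobutenyl-Bpin (bromoboration of 1-butyne).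
4. Carbonate 15 comes from hex-3-yn-2-ol by two hydrozirconation/Negishi couplings, first with 1-bromobut-1-yne and then with (E)-β-iodostyrene (from phenylacetylene).
5. Ring order: the route is acyclic through step 14; both carbocycles form together in step 15.

Assumptions: chain numbering C1–C12 is that of the acyclic pentaene (C1 = future CO2H carbon, C12 = PhCH=). The sense of induction of the new Ni catalyst cannot be predicted, so the ligand antipode that gives (6S) is assumed. CIP descriptors were derived by hand from the SMILES; the SMILES is authoritative.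

## Route

**Step 1**
Reactants: 1 prop-2-yn-1-ol
Product: 2 (E)-3-iodo-2-methylprop-2-en-1-ol
Conditions: Me3Al (3 equiv), Cp2ZrCl2 (0.25 equiv), CH2Cl2, 0 → 23 °C; then I2, THF, −30 → 0 °C
Reagents that add atoms: trimethylaluminium, C[Al](C)C; iodine, II
Why: Zr-catalysed syn-carboalumination (Negishi) puts Me on the internal and Al on the terminal alkyne carbon, and iodinolysis with retention gives only the E iodide, fixing the C2-methyl and the 2E geometry of the future dienophile.

**Step 2**
Reactants: 2 (E)-3-iodo-2-methylprop-2-en-1-ol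
Product: 3 (E)-tert-butyl[(3-iodo-2-methylprop-2-en-1-yl)oxy]dimethylsilane
Conditions: TBSCl, imidazole, CH2Cl2, 0 → 23 °C
Reagents that add atoms: TBSCl, CC(C)(C)[Si](C)(C)Cl
Why: Standard silylation; the TBS ether tolerates t-BuLi, organozinc and Ni(0) and is removed by fluoride in step 13.

**Step 3**
Reactants: 4 but-1-yne
Product: 5 2-[(1Z)-2-bromobut-1-en-1-yl]-4,4,5,5-tetramethyl-1,3,2-dioxaborolane
Conditions: BBr3 (1.0 equiv), CH2Cl2, −78 °C; then pinacol, −78 → 23 °C
Reagents that add atoms: boron tribromide, BrB(Br)Br; pinacol, CC(C)(O)C(C)(C)O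
Why: syn-Bromoboration of a terminal alkyne places Br on the internal carbon and B on the terminal carbon, cis to each other, and pinacol trapping gives the (Z)-β-bromoalkenylboronate that encodes the 4Z geometry.

**Step 4**
Reactants: 3 (E)-TBS-protected iodide; 5 (Z)-bromoalkenyl-Bpin
Product: 6 tert-butyl{[(2E,4Z)-4-ethyl-2-methyl-5-(4,4,5,5-tetramethyl-1,3,2-dioxaborolan-2-yl)penta-2,4-dien-1-yl]oxy}dimethylsilane
Conditions: 3, t-BuLi (2 equiv), Et2O, −78 °C; ZnBr2, THF, −78 → 0 °C; then 5, Pd(t-Bu3P)2 (2 mol %), THF, 23 °C
Reagents that add atoms: none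
Why: I/Li exchange and zincation occur with retention, and the Negishi coupling at C–Br proceeds with retention on both partners while the Bpin is inert without base, giving the dienylboronate with C3 cis to boron.

**Step 5**
Reactants: 7 hex-3-yn-2-ol (racemic)
Product: 8 tert-butyl(hex-3-yn-2-yloxy)dimethylsilane (racemic)
Conditions: TBSCl, imidazole, DMF, 23 °C
Reagents that add atoms: TBSCl, CC(C)(C)[Si](C)(C)Cl
Why: Standard silylation; it protects the carbinol through two hydrozirconation/Pd steps and makes the propargylic substituent bulky for regiocontrol.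

**Step 6**
Reactants: 4 but-1-yne
Product: 9 1-bromobut-1-yne
Conditions: NBS, AgNO3 (10 mol %), acetone, 23 °C; used as a solution
Reagents that add atoms: N-bromosuccinimide, O=C1CCC(=O)N1Br
Why: Ag-catalysed electrophilic bromination of a terminal alkyne, a routine route to 1-bromoalkynes.

**Step 7**
Reactants: 8 silyl ether of hex-3-yn-2-ol; 9 1-bromobut-1-yne
Product: 10 rac-(E)-tert-butyl[(4-ethyloct-3-en-5-yn-2-yl)oxy]dimethylsilane
Conditions: Cp2Zr(H)Cl (1.3 equiv), THF, 23 → 50 °C; ZnCl2, 0 °C; then 9, Pd(PPh3)4 (5 mol %), 23 °C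
Reagents that add atoms: none
Why: syn-Hydrozirconation under equilibrating conditions puts Zr on the ethyl-bearing carbon (away from CH(Me)OTBS), and Zr→Zn transmetalation with Negishi alkynylation (retention) gives the 7E trisubstituted alkene carrying the C8 ethyl.

**Step 8**
Reactants: 11 ethynylbenzene
Product: 12 (E)-(2-iodoethenyl)benzene
Conditions: Cp2Zr(H)Cl, THF, 23 °C; then I2, 0 °C
Reagents that add atoms: iodine, II
Why: syn-Hydrozirconation of a terminal alkyne followed by iodinolysis with retention gives only the E vinyl iodide.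

**Step 9**
Reactants: 10 enyne; 12 (E)-β-iodostyrene
Product: 13 rac-tert-butyl{[(3E,5E,7E)-4,6-diethyl-8-phenylocta-3,5,7-trien-2-yl]oxy}dimethylsilane
Conditions: Cp2Zr(H)Cl (1.2 equiv), THF, 23 → 40 °C; ZnCl2; then 12, Pd(PPh3)4 (5 mol %), THF, 23 °C
Reagents that add atoms: none
Why: Second syn-hydrozirconation places Zr on the ethyl-bearing alkyne carbon (distal to the bulky trisubstituted alkenyl group), and Negishi coupling with retention gives the all-E triene (9E, 11E).

**Step 10**
Reactants: 13 triene silyl ether
Product: 14 rac-(3E,5E,7E)-4,6-diethyl-8-phenylocta-3,5,7-trien-2-ol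
Conditions: TBAF, THF, 0 → 23 °C
Reagents that add atoms: none
Why: Fluoride desilylation; the polyene is untouched.

**Step 11**
Reactants: 14 trienol
Product: 15 rac-(3E,5E,7E)-4,6-diethyl-8-phenylocta-3,5,7-trien-2-yl methyl carbonate
Conditions: ClCO2Me, pyridine, DMAP (cat.), CH2Cl2, 0 °C; filtered through Et3N-deactivated silica and used at once
Reagents that add atoms: methyl chloroformate, COC(=O)Cl
Why: O-acylation of the secondary allylic alcohol; the carbonate is both the leaving group and the internal source of methoxide for base-free transmetalation.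

**Step 12 (key step)**
Reactants: 6 (2E,4Z)-dienylboronate; 15 racemic trienyl carbonate
Product: 16 tert-butyl{[(2E,4Z,6S,7E,9E,11E)-4,8,10-triethyl-2,6-dimethyl-12-phenyldodeca-2,4,7,9,11-pentaen-1-yl]oxy}dimethylsilane
Conditions: Ni(cod)2 (10 mol %), DTBM-SEGPHOS (12 mol %; the antipode that gives the (6S) product), 6 (1.3 equiv), THF–MeOH 10:1, degassed, dark, 0 → 23 °C
Reagents that add atoms: none (CO2 and MeOBpin are lost)
Why: Proposed new method: an enantioconvergent Ni(0)-catalysed allyl–alkenyl Suzuki–Miyaura coupling of a racemic, acyclic 1,3,3-trisubstituted allylic carbonate. Both enantiomers of 15 ionise (−CO2) to the same 1-methyl-3-ethyl-3-dienyl π-allyl–Ni(II)–OMe species; the methoxide transmetalates alkenyl-Bpin 6 without added base; the diastereomeric (allyl)Ni(alkenyl)L* complexes interconvert faster than they couple (reversible β-H elimination from the methyl terminus to a Ni–H/tetraene complex and re-insertion, or Ni(0)/Ni(II) allyl exchange); inner-sphere C(sp3)–C(sp2) reductive elimination at the less hindered methyl-bearing terminus is enantio-determining and sets C6, keeps the styryl-triene conjugated, never makes C8 σ-bound (so 7E survives), and retains the 4Z geometry of 6. Closest known reactions: Ni–H-catalysed enantioselective 1,2-hydroarylation of 1,3-dienes with arylboron reagents (same allyl–Ni–aryl intermediate) and stereospecific Ni/Pd Suzuki couplings of secondary allylic esters.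

**Step 13**
Reactants: 16 pentaene silyl ether
Product: 17 (2E,4Z,6S,7E,9E,11E)-4,8,10-triethyl-2,6-dimethyl-12-phenyldodeca-2,4,7,9,11-pentaen-1-ol
Conditions: TBAF, AcOH (1:1), THF, 0 °C
Reagents that add atoms: none
Why: Buffered fluoride desilylation removes the primary TBS group without deprotonating the bis-allylic C6–H.

**Step 14**
Reactants: 17 pentaenol
Product: 18 (2E,4Z,6S,7E,9E,11E)-4,8,10-triethyl-2,6-dimethyl-12-phenyldodeca-2,4,7,9,11-pentaenal
Conditions: Dess–Martin periodinane, NaHCO3, CH2Cl2, 0 °C; used directly
Reagents that add atoms: none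
Why: Mild, non-basic Dess–Martin oxidation of the primary allylic alcohol gives the enal dienophile without touching C6 or the alkene geometries.

**Step 15**
Reactants: 18 pentaenal
Product: 19 (1R,3aR,4R,5S,7aS)-3,5,7-triethyl-1,4-dimethyl-5-[(E)-2-phenylethenyl]-3a,4,5,7a-tetrahydro-1H-indene-4-carbaldehyde (trans ring fusion; CHO cis to styryl and to H-3a; C1-Me cis to H-7a)
Conditions: PhMe (0.01 M), BHT (cat.), 23 → 60 °C
Reagents that add atoms: none
Why: Thermal type-1 intramolecular Diels–Alder reaction (dienophile C2=C3, diene C7=C8–C9=C10, Z-alkene in the three-atom tether). The CHO-endo/tether-exo transition state gives the trans ring fusion; allylic 1,3-strain (C6–H eclipsing C7=C8 toward the C8 ethyl) sends the dienophile to the diene face anti to the C6 methyl; suprafacial addition transfers the 2E and 9E geometries into the two adjacent quaternary centres. The enal allows a temperature low enough to avoid [1,5]-H shift in the (4Z)-diene.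

**Step 16**
Reactants: 19 bicyclic aldehyde
Product: 20 spiculoic acid B, (1R,3aR,4R,5S,7aS)-3,5,7-triethyl-1,4-dimethyl-5-[(E)-2-phenylethenyl]-3a,4,5,7a-tetrahydro-1H-indene-4-carboxylic acid
Conditions: NaClO2, NaH2PO4, 2-methyl-2-butene (excess), t-BuOH/H2O, 0 → 23 °C
Reagents that add atoms: sodium chlorite, [Na+].[O-]Cl=O
Why: Pinnick oxidation works on hindered aldehydes; the α-carbon is quaternary so nothing can epimerise, and the scavenger protects the trisubstituted alkenes from HOCl.

## Compound list

1 | prop-2-yn-1-ol | C#CCO | starting material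
2 | (E)-3-iodo-2-methylprop-2-en-1-ol | OC/C(C)=C/I | intermediate
3 | (E)-tert-butyl[(3-iodo-2-methylprop-2-en-1-yl)oxy]dimethylsilane | CC(C)(C)[Si](C)(C)OC/C(C)=C/I | intermediate
4 | but-1-yne | CCC#C | starting material
5 | 2-[(1Z)-2-bromobut-1-en-1-yl]-4,4,5,5-tetramethyl-1,3,2-dioxaborolane | CC/C(Br)=C/B1OC(C)(C)C(C)(C)O1 | intermediate
6 | tert-butyl{[(2E,4Z)-4-ethyl-2-methyl-5-(pinacolatoboryl)penta-2,4-dien-1-yl]oxy}dimethylsilane | CC(C)(C)[Si](C)(C)OC/C(C)=C/C(CC)=C\B1OC(C)(C)C(C)(C)O1 | intermediate
7 | hex-3-yn-2-ol (racemic) | CCC#CC(C)O | starting material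
8 | tert-butyl(hex-3-yn-2-yloxy)dimethylsilane (racemic) | CCC#CC(C)O[Si](C)(C)C(C)(C)C | intermediate
9 | 1-bromobut-1-yne | CCC#CBr | intermediate
10 | rac-(E)-tert-butyl[(4-ethyloct-3-en-5-yn-2-yl)oxy]dimethylsilane | CCC#C/C(CC)=C/C(C)O[Si](C)(C)C(C)(C)C | intermediate
11 | ethynylbenzene | C#Cc1ccccc1 | starting material
12 | (E)-(2-iodoethenyl)benzene | I/C=C/c1ccccc1 | intermediate
13 | rac-tert-butyl{[(3E,5E,7E)-4,6-diethyl-8-phenylocta-3,5,7-trien-2-yl]oxy}dimethylsilane | CC(O[Si](C)(C)C(C)(C)C)/C=C(CC)/C=C(CC)/C=C/c1ccccc1 | intermediate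
14 | rac-(3E,5E,7E)-4,6-diethyl-8-phenylocta-3,5,7-trien-2-ol | CC(O)/C=C(CC)/C=C(CC)/C=C/c1ccccc1 | intermediate
15 | rac-(3E,5E,7E)-4,6-diethyl-8-phenylocta-3,5,7-trien-2-yl methyl carbonate | COC(=O)OC(C)/C=C(CC)/C=C(CC)/C=C/c1ccccc1 | intermediate
16 | tert-butyl{[(2E,4Z,6S,7E,9E,11E)-4,8,10-triethyl-2,6-dimethyl-12-phenyldodeca-2,4,7,9,11-pentaen-1-yl]oxy}dimethylsilane | CC(C)(C)[Si](C)(C)OC/C(C)=C/C(CC)=C\[C@@H](C)/C=C(CC)/C=C(CC)/C=C/c1ccccc1 | intermediate
17 | (2E,4Z,6S,7E,9E,11E)-4,8,10-triethyl-2,6-dimethyl-12-phenyldodeca-2,4,7,9,11-pentaen-1-ol | OC/C(C)=C/C(CC)=C\[C@@H](C)/C=C(CC)/C=C(CC)/C=C/c1ccccc1 | intermediate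
18 | (2E,4Z,6S,7E,9E,11E)-4,8,10-triethyl-2,6-dimethyl-12-phenyldodeca-2,4,7,9,11-pentaenal | O=C/C(C)=C/C(CC)=C\[C@@H](C)/C=C(CC)/C=C(CC)/C=C/c1ccccc1 | intermediate
19 | (1R,3aR,4R,5S,7aS)-3,5,7-triethyl-1,4-dimethyl-5-[(E)-2-phenylethenyl]-3a,4,5,7a-tetrahydro-1H-indene-4-carbaldehyde | CCC1=C[C@@](/C=C/c2ccccc2)(CC)[C@](C)(C=O)[C@H]2C(CC)=C[C@@H](C)[C@H]12 | intermediate
20 | spiculoic acid B | CCC1=C[C@@](/C=C/c2ccccc2)(CC)[C@](C)(C(=O)O)[C@H]2C(CC)=C[C@@H](C)[C@H]12 | target

## Step count and risks

Total steps: 16.
Longest linear sequence: 10 (steps 5, 7, 9, 10, 11, 12, 13, 14, 15, 16 from hex-3-yn-2-ol).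

Three steps most likely to fail:

1. **Step 12 (proposed new Ni-catalysed enantioconvergent allyl–alkenyl coupling).** Risks are low ee, reductive elimination at the wrong allyl terminus or further along the polyene, and elimination to the tetraene. Fallback (known chemistry): make the carbonate as a single enantiomer and use chirality transfer instead of catalyst control. Prepare (R)-hex-3-yn-2-ol by asymmetric transfer hydrogenation of hex-3-yn-2-one or by C-ethylation of commercial (R)-but-3-yn-2-ol, run steps 5–11 unchanged to (R)-15, and couple it with 6 in a stereospecific Pd(0)- or Ni(0)-catalysed allylic Suzuki coupling with an achiral phosphine. The normal net inversion (anti oxidative addition, inner-sphere reductive elimination) gives (6S)-16.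

2. **Step 15 (IMDA).** Risks are a poor endo/exo ratio (trans versus cis ring fusion), poor facial selectivity, or slow reaction at the hindered diene terminus (inside ethyl on C10, two adjacent quaternary centres). Fallback: run the cycloaddition at the acid oxidation level. Oxidise 18 to the pentaenoic acid first (Pinnick on the unhindered dienal, 0 °C) and cyclise it as its acyloxyborane (BH3·THF or a catecholborane-type activator, low temperature), a known strongly activated form of unsaturated acids in Diels–Alder reactions. The cycloadduct is then 20 directly and step 16 disappears.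

3. **Step 9 (hydrozirconation of the conjugated enyne and Negishi coupling).** Risks are Zr adding at the wrong alkyne carbon and isomerisation of the dienylzirconium. Fallback: build C9=C10 by sequential coupling of a 1,1-dibromoalkene instead of alkyne hydrometalation. Convert the vinylzirconium from 8 to the vinyl iodide, then to the (E)-enal TBSO–CH(Me)–CH=C(Et)–CHO (t-BuLi, DMF) and the 1,1-dibromodiene (CBr4, PPh3). Then carry out a trans-selective Pd-catalysed coupling with (E)-styryl-Bpin (from 11 and pinacolborane), followed by ethylation of the remaining (Z)-bromide with Et2Zn and Pd(t-Bu3P)2 (retention) to give 13.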